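**Retrosynthetic overview**

1. Target 10 ⇒ isoflavone 9: the only stereocenter (C3) is made last, by enantioselective hydride/proton transfer to C2/C3 (isoflavone-reductase logic), so nothing can epimerise it afterwards.
2. 9 ⇒ dibromo triol 7 + 2 × prenylstannane 8: both prenyl groups in one double Stille coupling (C6 and C5′).
3. 7 ⇒ trimethyl ether 6: global O-demethylation before any acid-sensitive group exists.
4. 6 ⇒ chalcone 3 (key step, one flask): ring C is closed by intramolecular oxa-Michael addition (flavanone 4), then ring B moves from C2 to C3 by an oxidative 1,2-aryl shift (isoflavone-synthase logic).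
5. 3 ⇒ 1 + 2 by Claisen–Schmidt condensation; rings A and B are bought, ring C is the only ring formed (step 2).

Assumption: the target is taken exactly as the SMILES, i.e. the (3S)-isoflavanone (CIP order at C3: C4 > C2 > C1′ > H); 1, 2 and 8 are bought as catalogue items.

**Route**

Step 1
Reactants: 1 5-bromopaeonol [1-(5-bromo-2-hydroxy-4-methoxyphenyl)ethan-1-one]; 2 5-bromo-2,4-dimethoxybenzaldehyde
Product: 3 (E)-1-(5-bromo-2-hydroxy-4-methoxyphenyl)-3-(5-bromo-2,4-dimethoxyphenyl)prop-2-en-1-one
Conditions: KOH (50% aq), EtOH, rt, 48 h; acidic work-up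
Reagents that add atoms: none
Why: Claisen–Schmidt aldol condensation, in which the ketone enolate adds to the non-enolisable aldehyde and E1cB dehydration gives the conjugated (E)-enone; aryl bromides and methyl ethers are inert to aqueous KOH and no stereocenter is formed.

Step 2
Reactants: 3 the 2′-hydroxychalcone from step 1
Product: 6 the isoflavone 6-bromo-3-(5-bromo-2,4-dimethoxyphenyl)-7-methoxy-4H-chromen-4-one, via flavanone 4 (not isolated), via 3-iodanylflavanone 5 (not isolated)
Conditions: TsOH·H2O (0.2 equiv), MeCN, 80 °C, 1 h; then PhI(OH)OTs (1.3 equiv), 80 °C, 3 h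
Reagents that add atoms: none
Why: Proposed new method: acid closes ring C by 6-endo oxa-Michael addition of the chelated phenol (3 ⇌ racemic flavanone 4), the trivalent iodine reagent PhI(OH)OTs then traps the C3 enol of 4 (or the alkene of residual 3, which converges on the same species) as the trans C3 λ3-iodane 5, and the electron-rich 2,4-dimethoxyphenyl group, antiperiplanar to the departing PhI, shifts from C2 to C3 through a phenonium ion before the C2 oxocarbenium ion loses H3 to give the isoflavone; the closest known reaction type is the 2,3-aryl migration of isolated flavanones to isoflavones with PhI(OH)OTs in MeCN (and the trivalent thallium rearrangement of 2′-hydroxychalcones in methanol); the bromines block the most nucleophilic arene positions, the methyl ethers are acid-stable, and the stereocentres of racemic 4 and 5 vanish in 6.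

Step 3
Reactants: 6 the trimethyl ether isoflavone from step 2
Product: 7 6-bromo-3-(5-bromo-2,4-dihydroxyphenyl)-7-hydroxy-4H-chromen-4-one
Conditions: BBr3 (8 equiv), CH2Cl2, −78 °C → rt, 16 h; then MeOH, H2O
Reagents that add atoms: none
Why: Lewis-acid ether cleavage (BBr3 demethylation), in which O–B coordination is followed by SN2 attack of bromide on each methyl group; the chromone and the aryl bromides are inert, and the step is placed before any prenyl group or stereocenter exists.

Step 4
Reactants: 7 the dibromo triol isoflavone from step 3; 8 tributyl(3-methylbut-2-en-1-yl)stannane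
Product: 9 3-[2,4-dihydroxy-5-(3-methylbut-2-en-1-yl)phenyl]-7-hydroxy-6-(3-methylbut-2-en-1-yl)-4H-chromen-4-one
Conditions: 8 (3 equiv), Pd(PPh3)4 (10 mol %), DMF, 95 °C, 12 h
Reagents that add atoms: none
Why: Twofold Stille (Migita–Kosugi–Stille) cross-coupling, in which zerovalent palladium inserts into each C–Br bond, the allyl group is transferred from tin and reductive elimination at the less hindered allyl terminus gives the linear prenyl groups; free phenols and the chromone tolerate these neutral conditions and no stereocenter is formed.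

Step 5
Reactants: 9 the diprenyl isoflavone from step 4
Product: 10 (3S)-3-[2,4-dihydroxy-5-(3-methylbut-2-en-1-yl)phenyl]-7-hydroxy-6-(3-methylbut-2-en-1-yl)-2,3-dihydro-4H-chromen-4-one
Conditions: diethyl 2,6-dimethyl-1,4-dihydropyridine-3,5-dicarboxylate (Hantzsch ester, 1.3 equiv), 3,3′-bis(2,4,6-triisopropylphenyl)-1,1′-binaphthyl-2,2′-diyl N-triflylphosphoramide (10 mol %, the enantiomer that gives the (3S) product), CHCl3/toluene 1:1, 4 Å MS, 0 °C → rt, dark
Reagents that add atoms: none
Why: Proposed new method: the chiral acid activates the chromone carbonyl as a 4-hydroxybenzopyrylium ion pair, the dihydropyridine delivers hydride to C2 as NADPH does in isoflavone reductase, and the resulting 3-aryl enol is protonated at C3 inside the chiral phosphoramide ion pair, which sets the (3S) center (a first run, checked by chiral HPLC and CD, settles the choice of catalyst enantiomer); the closest known reaction types are the chiral Brønsted acid/Hantzsch ester transfer hydrogenation of 3-substituted quinolines and of benzopyrylium ions and the chiral-acid-catalysed enantioselective protonation of 2-aryl cycloalkanone enol derivatives; the acid is too weak to protonate the isolated prenyl alkenes, the aryl ketone is not reduced, and with no base present and no later step C3 is not scrambled.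

**Compound list**

1 | 1-(5-bromo-2-hydroxy-4-methoxyphenyl)ethan-1-one (5-bromopaeonol) | CC(=O)c1cc(Br)c(OC)cc1O | starting material
2 | 5-bromo-2,4-dimethoxybenzaldehyde | O=Cc1cc(Br)c(OC)cc1OC | starting material
3 | (E)-1-(5-bromo-2-hydroxy-4-methoxyphenyl)-3-(5-bromo-2,4-dimethoxyphenyl)prop-2-en-1-one | COc1cc(O)c(cc1Br)C(=O)/C=C/c1cc(Br)c(OC)cc1OC | intermediate
4 | rac-6-bromo-2-(5-bromo-2,4-dimethoxyphenyl)-7-methoxychroman-4-one (flavanone, racemic) | COc1cc2OC(CC(=O)c2cc1Br)c1cc(Br)c(OC)cc1OC | intermediate
5 | rac-trans-6-bromo-2-(5-bromo-2,4-dimethoxyphenyl)-7-methoxy-3-[phenyl(tosyloxy)-λ3-iodanyl]chroman-4-one (racemic) | COc1cc2OC(c3cc(Br)c(OC)cc3OC)C(I(c3ccccc3)OS(=O)(=O)c3ccc(C)cc3)C(=O)c2cc1Br | intermediate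
6 | 6-bromo-3-(5-bromo-2,4-dimethoxyphenyl)-7-methoxy-4H-chromen-4-one | COc1cc2occ(-c3cc(Br)c(OC)cc3OC)c(=O)c2cc1Br | intermediate
7 | 6-bromo-3-(5-bromo-2,4-dihydroxyphenyl)-7-hydroxy-4H-chromen-4-one | Oc1cc2occ(-c3cc(Br)c(O)cc3O)c(=O)c2cc1Br | intermediate
8 | tributyl(3-methylbut-2-en-1-yl)stannane | CCCC[Sn](CCCC)(CCCC)CC=C(C)C | starting material
9 | 3-[2,4-dihydroxy-5-(3-methylbut-2-en-1-yl)phenyl]-7-hydroxy-6-(3-methylbut-2-en-1-yl)-4H-chromen-4-one | CC(C)=CCc1cc2c(cc1O)occ(-c1cc(CC=C(C)C)c(O)cc1O)c2=O | intermediate
10 | (3S)-3-[2,4-dihydroxy-5-(3-methylbut-2-en-1-yl)phenyl]-7-hydroxy-6-(3-methylbut-2-en-1-yl)-2,3-dihydro-4H-chromen-4-one | CC(C)=CCc1cc2c(cc1O)OC[C@H](c1cc(CC=C(C)C)c(O)cc1O)C2=O | target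

**Step count and risks**

Total steps: 5. Longest linear sequence: 5 steps (1 or 2 → 3 → 6 → 7 → 9 → 10).

The step most likely to fail is step 5. The transfer hydrogenation has no precedent on an isoflavone, so the rate or the ee may be low, and the acid could cyclise a prenyl group onto its neighbouring phenol. The fallback sets out from 9 and comes back at 10:
- 9 is protected with MOMCl and iPr2NEt in CH2Cl2 to give the tris-MOM isoflavone F3.
- Noyori–Ikariya asymmetric transfer hydrogenation with RuCl[(S,S)-TsDPEN](p-cymene) and HCO2H/Et3N (5:2) in EtOAc at 40 °C reduces the C2=C3 bond and then the ketone. Dynamic kinetic resolution of the base-labile C3 gives the cis-(3S,4S)-isoflavan-4-ol F4.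
- Dess–Martin periodinane buffered with NaHCO3 in CH2Cl2 at 0 °C reoxidises C4 without touching C3 and gives the (3S)-isoflavanone tris-MOM ether F5.
- ZnBr2 and n-PrSH in CH2Cl2 at 0 °C remove the MOM groups within minutes and deliver 10.

The second is step 2. The iodane 5 may eliminate to the flavone or collapse to a 3-tosyloxyflavanone instead of undergoing the aryl shift, and residual chalcone may not be funnelled cleanly. The fallback sets out from 3 and comes back at 6:
- The open-chain chalcone is rearranged with Tl(NO3)3·3H2O (trivalent thallium) in MeOH/HC(OMe)3 at rt. The aryl shift then precedes ring closure and gives the racemic acetal 1-(5-bromo-2-hydroxy-4-methoxyphenyl)-2-(5-bromo-2,4-dimethoxyphenyl)-3,3-dimethoxypropan-1-one F1.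
- 10% HCl in MeOH at 60 °C closes ring C and eliminates methanol to give 6.

The third is step 4. Prenyl transfer from tin can give branched 1,1-dimethylallyl isomers, and oxidative addition next to free phenols may be slow. The fallback sets out from 7 and comes back at 9:
- 7 is coupled with allyltributylstannane (Pd(PPh3)4, DMF, 90 °C), which has no regiochemical ambiguity, to give the diallyl isoflavone 6-allyl-3-(5-allyl-2,4-dihydroxyphenyl)-7-hydroxy-4H-chromen-4-one F2.
- Olefin cross-metathesis with excess 2-methylbut-2-ene and the second-generation Grubbs catalyst RuCl2(=CHPh)(PCy3)(H2IMes) in CH2Cl2 at 40 °C converts both allyl groups into prenyl groups and gives 9.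

**Further compounds**

F1 | step 2 | rac-1-(5-bromo-2-hydroxy-4-methoxyphenyl)-2-(5-bromo-2,4-dimethoxyphenyl)-3,3-dimethoxypropan-1-one | COc1cc(O)c(cc1Br)C(=O)C(C(OC)OC)c1cc(Br)c(OC)cc1OC
F2 | step 4 | 6-allyl-3-(5-allyl-2,4-dihydroxyphenyl)-7-hydroxy-4H-chromen-4-one | C=CCc1cc2c(cc1O)occ(-c1cc(CC=C)c(O)cc1O)c2=O
F3 | step 5 | 3-[2,4-bis(methoxymethoxy)-5-(3-methylbut-2-en-1-yl)phenyl]-7-(methoxymethoxy)-6-(3-methylbut-2-en-1-yl)-4H-chromen-4-one | CC(C)=CCc1cc2c(cc1OCOC)occ(-c1cc(CC=C(C)C)c(OCOC)cc1OCOC)c2=O
F4 | step 5 | (3S,4S)-cis-3-[2,4-bis(methoxymethoxy)-5-(3-methylbut-2-en-1-yl)phenyl]-7-(methoxymethoxy)-6-(3-methylbut-2-en-1-yl)chroman-4-ol | O[C@H]1[C@@H](c2cc(CC=C(C)C)c(OCOC)cc2OCOC)COc2cc(OCOC)c(CC=C(C)C)cc21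
F5 | step 5 | (3S)-3-[2,4-bis(methoxymethoxy)-5-(3-methylbut-2-en-1-yl)phenyl]-7-(methoxymethoxy)-6-(3-methylbut-2-en-1-yl)chroman-4-one | CC(C)=CCc1cc2c(cc1OCOC)OC[C@H](c1cc(CC=C(C)C)c(OCOC)cc1OCOC)C2=O
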